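## Retrosynthetic overview

1. The target (19) comes from enantioselective ketoreductase reduction of the C5 ketone of dione 18; the only stereocentre is set in the last step.
2. The γ-pyranone ring is the only ring made (the carbocycle is bought as cyclohexane-1,3-dione): acid cyclodehydration of tetraketone 17, which comes from C-acylation of cyclohexane-1,3-dione with the ketal-masked β-keto acid 13.
3. β-Keto ester 11 comes from γ-alkylation of the ethyl acetoacetate dianion with (Z)-1-bromohexadec-11-ene 8.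
4. The Z-olefin comes from Lindlar semi-hydrogenation of the alkyne made from hex-1-yne and TBS-protected 10-bromodecan-1-ol.
5. Ring order: carbocycle pre-formed, then pyranone ring (step 11), then C5 carbinol (step 12).

Assumption: a Prelog-type, S-selective ketoreductase that accepts 18 is found by routine screening of a commercial ketoreductase panel.

Convention: numbers go to substrates, building blocks, in-flask intermediates and products; simple atom-donating reagents (TBSCl, CBr4, ethylene glycol, LiOH, water) are given by name and SMILES on the reagent line.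

## Route

Step 1
Reactants: 1 10-bromodecan-1-ol
Product: 2 [(10-bromodecyl)oxy](tert-butyl)dimethylsilane
Conditions: TBSCl (1.1 equiv), imidazole (1.5 equiv), DMF, 0 °C → rt
Reagents that add atoms: tert-butyl(chloro)dimethylsilane, CC(C)(C)[Si](C)(C)Cl
Why: Silyl ether protection of the primary alcohol keeps the OH from quenching the acetylide in step 2, creates no stereocentre and is stable to organolithiums.

Step 2
Reactants: 3 hex-1-yne; 2 [(10-bromodecyl)oxy](tert-butyl)dimethylsilane
Product: 5 tert-butyl(hexadec-11-yn-1-yloxy)dimethylsilane, via hex-1-ynyllithium 4 (not isolated)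
Conditions: 3 (1.5 equiv), n-BuLi (1.4 equiv), THF, −78 → 0 °C; then 2, DMPU, 0 °C → rt
Reagents that add atoms: hex-1-yne (3), CCCCC#C
Why: SN2 alkylation of a lithium acetylide with an unhindered primary bromide in a dipolar co-solvent is a standard C–C bond formation and leaves the silyl ether intact.

Step 3
Reactants: 5 tert-butyl(hexadec-11-yn-1-yloxy)dimethylsilane
Product: 6 hexadec-11-yn-1-ol
Conditions: p-TsOH·H2O (5 mol%), MeOH, rt
Reagents that add atoms: none
Why: Acid-catalysed methanolysis (desilylation) of a primary TBS ether is fast and does not touch the internal alkyne.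

Step 4
Reactants: 6 hexadec-11-yn-1-ol
Product: 7 (Z)-hexadec-11-en-1-ol
Conditions: H2 (1 atm), Lindlar catalyst (Pd/CaCO3–Pb), quinoline, EtOAc, rt, stopped after 1 equiv H2
Reagents that add atoms: none
Why: Lindlar semi-hydrogenation delivers H2 syn on the poisoned Pd surface, giving the Z-alkene (typically >97:3) without over-reduction.

Step 5
Reactants: 7 (Z)-hexadec-11-en-1-ol
Product: 8 (Z)-1-bromohexadec-11-ene
Conditions: CBr4 (1.2 equiv), PPh3 (1.25 equiv), CH2Cl2, 0 °C
Reagents that add atoms: carbon tetrabromide, BrC(Br)(Br)Br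
Why: The Appel reaction converts the primary alcohol to the bromide under neutral conditions, so no HBr is present to add to or isomerise the Z-olefin.

Step 6
Reactants: 9 ethyl acetoacetate; 8 (Z)-1-bromohexadec-11-ene
Product: 11 ethyl (Z)-3-oxoicos-15-enoate, via ethyl acetoacetate dilithium dianion 10 (not isolated)
Conditions: 9 (1.3 equiv), LDA (2.6 equiv), THF, 0 °C; then 8, 0 °C → rt; 1 M HCl quench
Reagents that add atoms: ethyl acetoacetate (9), CCOC(=O)CC(C)=O
Why: In the Huckin–Weiler dianion alkylation the more basic terminal (γ) carbanion reacts selectively with the primary bromide, giving the chain-extended β-keto ester.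

Step 7
Reactants: 11 ethyl (Z)-3-oxoicos-15-enoate
Product: 12 ethyl 2-{2-[(Z)-heptadec-12-en-1-yl]-1,3-dioxolan-2-yl}acetate
Conditions: ethylene glycol (5 equiv), p-TsOH·H2O (5 mol%), benzene, reflux, Dean–Stark
Reagents that add atoms: ethane-1,2-diol, OCCO
Why: Acid-catalysed ketalisation driven by azeotropic water removal masks the ketone so the β-keto acid can be unveiled and activated without decarboxylation.

Step 8
Reactants: 12 ethyl 2-{2-[(Z)-heptadec-12-en-1-yl]-1,3-dioxolan-2-yl}acetate
Product: 13 2-{2-[(Z)-heptadec-12-en-1-yl]-1,3-dioxolan-2-yl}acetic acid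
Conditions: LiOH·H2O (3 equiv), THF/EtOH/H2O, rt → 40 °C; then 1 M HCl to pH 4, 0 °C
Reagents that add atoms: lithium hydroxide, [Li+].[OH-]
Why: Saponification (BAc2 ester hydrolysis) proceeds cleanly because the dioxolane is base-stable, and cold acidification to pH 4 frees the acid without opening the ketal.

Step 9
Reactants: 13 2-{2-[(Z)-heptadec-12-en-1-yl]-1,3-dioxolan-2-yl}acetic acid; 14 cyclohexane-1,3-dione
Product: 16 2-(2-{2-[(Z)-heptadec-12-en-1-yl]-1,3-dioxolan-2-yl}acetyl)-3-hydroxycyclohex-2-en-1-one, via enol ester 15 (not isolated)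
Conditions: DCC (1.2 equiv), DMAP (0.3 equiv), Et3N (1.2 equiv), CH2Cl2, 0 °C → rt, 24 h
Reagents that add atoms: cyclohexane-1,3-dione (14), O=C1CCCC(=O)C1
Why: Steglich O-acylation of the dione enol is followed in the same pot by the DMAP-mediated 1,3-O→C acyl shift (Fries-type rearrangement) to the thermodynamically favoured, hydrogen-bonded 2-acyl-1,3-dione.

Step 10
Reactants: 16 2-(2-{2-[(Z)-heptadec-12-en-1-yl]-1,3-dioxolan-2-yl}acetyl)-3-hydroxycyclohex-2-en-1-one
Product: 17 3-hydroxy-2-[(Z)-3-oxoicos-15-enoyl]cyclohex-2-en-1-one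
Conditions: 2 M HCl/THF (1:4), rt
Reagents that add atoms: water, O
Why: Acid-catalysed ketal hydrolysis liberates the side-chain ketone, while the enolised triketone and the isolated Z-olefin are inert to dilute acid at room temperature.

Step 11
Reactants: 17 3-hydroxy-2-[(Z)-3-oxoicos-15-enoyl]cyclohex-2-en-1-one
Product: 18 2-[(Z)-heptadec-12-en-1-yl]-7,8-dihydro-4H-chromene-4,5(6H)-dione
Conditions: p-TsOH·H2O (10 mol%), toluene, reflux, Dean–Stark, 1–2 h
Reagents that add atoms: none
Why: Acid-catalysed cyclodehydration of the 1,3,5-tricarbonyl unit (ring enol oxygen adds to the side-chain ketone, the hemiketal loses water) gives the γ-pyranone; the symmetric dione allows only one regioisomer and acid favours O-cyclisation over C-aldol aromatisation.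

Step 12
Reactants: 18 2-[(Z)-heptadec-12-en-1-yl]-7,8-dihydro-4H-chromene-4,5(6H)-dione
Product: 19 (5S)-2-[(Z)-heptadec-12-en-1-yl]-5-hydroxy-5,6,7,8-tetrahydro-4H-chromen-4-one
Conditions: Prelog-selective ketoreductase (NADPH-dependent alcohol dehydrogenase), NADP+ (cat.), i-PrOH (20 vol%), KPi buffer pH 7.0, MgSO4 (2 mM), DMSO (10 vol%), 30 °C
Reagents that add atoms: none
Why: In this biocatalytic asymmetric ketone reduction the ketoreductase delivers hydride from NADPH (recycled by i-PrOH) to the re face of the C5 ketone only, setting the single stereocentre as S (the tetralone-type Prelog outcome), while the cross-conjugated pyranone C4=O is not a substrate.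

## Compound list

1 | 10-bromodecan-1-ol | OCCCCCCCCCCBr | starting material
2 | [(10-bromodecyl)oxy](tert-butyl)dimethylsilane | CC(C)(C)[Si](C)(C)OCCCCCCCCCCBr | intermediate
3 | hex-1-yne | CCCCC#C | starting material
4 | hex-1-ynyllithium | CCCCC#C[Li] | intermediate
5 | tert-butyl(hexadec-11-yn-1-yloxy)dimethylsilane | CCCCC#CCCCCCCCCCCO[Si](C)(C)C(C)(C)C | intermediate
6 | hexadec-11-yn-1-ol | CCCCC#CCCCCCCCCCCO | intermediate
7 | (Z)-hexadec-11-en-1-ol | CCCC/C=C\CCCCCCCCCCO | intermediate
8 | (Z)-1-bromohexadec-11-ene | CCCC/C=C\CCCCCCCCCCBr | intermediate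
9 | ethyl acetoacetate | CCOC(=O)CC(C)=O | starting material
10 | ethyl acetoacetate dilithium dianion | [Li+].[Li+].C=C([O-])C=C([O-])OCC | intermediate
11 | ethyl (Z)-3-oxoicos-15-enoate | CCCC/C=C\CCCCCCCCCCCC(=O)CC(=O)OCC | intermediate
12 | ethyl 2-{2-[(Z)-heptadec-12-en-1-yl]-1,3-dioxolan-2-yl}acetate | CCCC/C=C\CCCCCCCCCCCC1(CC(=O)OCC)OCCO1 | intermediate
13 | 2-{2-[(Z)-heptadec-12-en-1-yl]-1,3-dioxolan-2-yl}acetic acid | CCCC/C=C\CCCCCCCCCCCC1(CC(=O)O)OCCO1 | intermediate
14 | cyclohexane-1,3-dione | O=C1CCCC(=O)C1 | starting material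
15 | 3-oxocyclohex-1-en-1-yl 2-{2-[(Z)-heptadec-12-en-1-yl]-1,3-dioxolan-2-yl}acetate | CCCC/C=C\CCCCCCCCCCCC1(CC(=O)OC2=CC(=O)CCC2)OCCO1 | intermediate
16 | 2-(2-{2-[(Z)-heptadec-12-en-1-yl]-1,3-dioxolan-2-yl}acetyl)-3-hydroxycyclohex-2-en-1-one | CCCC/C=C\CCCCCCCCCCCC1(CC(=O)C2=C(O)CCCC2=O)OCCO1 | intermediate
17 | 3-hydroxy-2-[(Z)-3-oxoicos-15-enoyl]cyclohex-2-en-1-one (enol form of 2-[(Z)-3-oxoicos-15-enoyl]cyclohexane-1,3-dione) | CCCC/C=C\CCCCCCCCCCCC(=O)CC(=O)C1=C(O)CCCC1=O | intermediate
18 | 2-[(Z)-heptadec-12-en-1-yl]-7,8-dihydro-4H-chromene-4,5(6H)-dione | CCCC/C=C\CCCCCCCCCCCc1cc(=O)c2c(o1)CCCC2=O | intermediate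
19 | (5S)-2-[(Z)-heptadec-12-en-1-yl]-5-hydroxy-5,6,7,8-tetrahydro-4H-chromen-4-one | CCCC/C=C\CCCCCCCCCCCc1cc(=O)c2c(o1)CCC[C@@H]2O | target

## Summary and fallbacks

Total step count: 12. Longest linear sequence: 12 steps (from 10-bromodecan-1-ol 1; compounds 3, 9 and 14 are bought and enter as partners).

The three steps most likely to fail:

**Step 12 (ketoreductase reduction).** The enzyme may not accept the lipophilic C17-chain substrate or may give low ee. The fallback sets out from 18 and comes back at 19. Luche reduction of 18 (NaBH4, CeCl3·7H2O, MeOH, −20 °C) reduces only the C5 ketone and gives racemic 2-[(Z)-heptadec-12-en-1-yl]-5-hydroxy-5,6,7,8-tetrahydro-4H-chromen-4-one F1. A lipase (immobilised Candida antarctica lipase B) with vinyl acetate in MTBE at 30 °C then acetylates only the R enantiomer (Kazlauskas rule, as for 1-tetralol) to (5R)-2-[(Z)-heptadec-12-en-1-yl]-4-oxo-5,6,7,8-tetrahydro-4H-chromen-5-yl acetate F2. The untouched S alcohol is 19, separated by chromatography at about 50% conversion.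

**Step 11 (acid cyclodehydration).** Ring closure of the strongly chelated triketone may be sluggish, or the hot sulfonic acid may isomerise the Z-olefin. The fallback sets out from 11 and comes back at 18; it replaces dehydration by an addition–elimination ring closure under nearly neutral conditions and bypasses steps 7–11. Triethyl orthoformate, EtOH and cat. H2SO4 convert 11 into ethyl (2E,15Z)-3-ethoxyicosa-2,15-dienoate F3. KOH in aqueous EtOH, then cold acidification to pH 4, gives (2E,15Z)-3-ethoxyicosa-2,15-dienoic acid F4. DCC/DMAP/Et3N coupling with 14 (as in step 9) gives 2-[(2E,15Z)-3-ethoxyicosa-2,15-dienoyl]-3-hydroxycyclohex-2-en-1-one F5. With PPTS in toluene at 60 °C, F5 closes by oxa-Michael addition of the ring enol and loss of ethanol to 18.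

**Step 6 (dianion alkylation).** A long-chain unactivated bromide can give low conversion, elimination or O-alkylation. The fallback sets out from 8 and comes back at 11; it builds the β-keto ester by acylation instead of alkylation. Diethyl malonate, NaOEt, EtOH at reflux with 8 gives diethyl 2-[(Z)-hexadec-11-en-1-yl]propanedioate F6. KOH in aqueous EtOH at reflux, then acidification, gives 2-[(Z)-hexadec-11-en-1-yl]propanedioic acid F7, which loses CO2 at 150 °C to give (Z)-octadec-13-enoic acid F8. Meldrum's acid, DCC and DMAP in CH2Cl2 give 5-[(Z)-1-hydroxyoctadec-13-en-1-ylidene]-2,2-dimethyl-1,3-dioxane-4,6-dione F9. Refluxing F9 in EtOH (acylketene ethanolysis) gives 11.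

Further compounds

F1 | step 12 | racemic 2-[(Z)-heptadec-12-en-1-yl]-5-hydroxy-5,6,7,8-tetrahydro-4H-chromen-4-one | CCCC/C=C\CCCCCCCCCCCc1cc(=O)c2c(o1)CCCC2O
F2 | step 12 | (5R)-2-[(Z)-heptadec-12-en-1-yl]-4-oxo-5,6,7,8-tetrahydro-4H-chromen-5-yl acetate | CCCC/C=C\CCCCCCCCCCCc1cc(=O)c2c(o1)CCC[C@H]2OC(C)=O
F3 | step 11 | ethyl (2E,15Z)-3-ethoxyicosa-2,15-dienoate | CCCC/C=C\CCCCCCCCCCC/C(OCC)=C\C(=O)OCC
F4 | step 11 | (2E,15Z)-3-ethoxyicosa-2,15-dienoic acid | CCCC/C=C\CCCCCCCCCCC/C(OCC)=C\C(=O)O
F5 | step 11 | 2-[(2E,15Z)-3-ethoxyicosa-2,15-dienoyl]-3-hydroxycyclohex-2-en-1-one | CCCC/C=C\CCCCCCCCCCC/C(OCC)=C\C(=O)C1=C(O)CCCC1=O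
F6 | step 6 | diethyl 2-[(Z)-hexadec-11-en-1-yl]propanedioate | CCCC/C=C\CCCCCCCCCCC(C(=O)OCC)C(=O)OCC
F7 | step 6 | 2-[(Z)-hexadec-11-en-1-yl]propanedioic acid | CCCC/C=C\CCCCCCCCCCC(C(=O)O)C(=O)O
F8 | step 6 | (Z)-octadec-13-enoic acid | CCCC/C=C\CCCCCCCCCCCC(=O)O
F9 | step 6 | 5-[(Z)-1-hydroxyoctadec-13-en-1-ylidene]-2,2-dimethyl-1,3-dioxane-4,6-dione | CCCC/C=C\CCCCCCCCCCCC(O)=C1C(=O)OC(C)(C)OC1=O
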